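**Plan**

- The target is prostaglandin E3 1,15-lactone 11-acetate (prostaglandin numbering C1–C20 is used throughout). Retrosynthetic cuts, in order: the O11 acetyl; C5=C6 (ring-closing metathesis of the 13-membered lactone); C7–C8 (decarboxylative allylation); then C10–C11 together with C8–C9, which lifts the CH2–C(=O) unit C10–C9 out of the cyclopentanone; finally C13=C14 (Wittig) and the C1–O15 ester.
- Enabling feature: in the cyclopentanone, C11 bears oxygen (donor) and C8 is α to C9 and can bear an ester (acceptor), and both flank C12. C8–C12–C11 is therefore drawn as a siloxy/ester donor–acceptor cyclopropane (extra C8–C11 bond, extra ester on C8), and C9–C10 as a ketene acetal.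
- Forward: a (Z)-silyl enol ether and allyl diazoacetate give the cyclopropane; the ω-chain and the hexenoate are attached to it; a formal [3+2] ring expansion (3 to 5) builds the cyclopentanone; the allyl ester becomes the C8 allyl group with loss of CO2; metathesis closes the lactone; TBS is exchanged for acetyl.
- Stereochemistry: C15 from (S)-epichlorohydrin; C12 from the copper/bis(oxazoline) cyclopropanation; C11 and C8 from C12 during and after the ring expansion; 17Z by Lindlar reduction, 13E by the Wittig step, 5Z by the metathesis catalyst.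

Key step: step 11

Assumption: the (S,S)-bis(oxazoline) ligand in step 7 is taken to give the cyclopropane enantiomer drawn; if the sense of induction is the opposite, the (R,R)-ligand is used. (TBS = tert-butyldimethylsilyl, PMB = 4-methoxybenzyl, TES = triethylsilyl.)

**Route**

Step 1
Reactants: 1 (S)-epichlorohydrin; 2 but-1-yne
Product: 4 (S)-1-chlorohept-4-yn-2-ol, via but-1-yn-1-yllithium 3 (not isolated)
Conditions: n-BuLi, THF, −78 °C; BF3·OEt2; 1, −78 °C; H2O
Reagents that add atoms: none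
Why: Lewis-acid-assisted epoxide opening by a lithium acetylide should occur at the unsubstituted epoxide carbon and not at the chloride, so the stereocentre of 1 becomes C15 unchanged.

Step 2
Reactants: 4 (S)-1-chlorohept-4-yn-2-ol
Product: 5 (S,Z)-1-chlorohept-4-en-2-ol
Conditions: H2 (1 atm), Pd/CaCO3 poisoned by Pb(OAc)2 (Lindlar catalyst), quinoline, EtOAc, rt
Reagents that add atoms: none
Why: Lindlar semihydrogenation adds H2 syn to the alkyne and stops at the Z-alkene, which becomes the 17Z olefin.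

Step 3
Reactants: 5 (S,Z)-1-chlorohept-4-en-2-ol
Product: 6 [(2S,4Z)-2-hydroxyhept-4-en-1-yl]triphenylphosphonium iodide
Conditions: PPh3, NaI, MeCN, reflux
Reagents that add atoms: triphenylphosphine c1ccc(cc1)P(c1ccccc1)c1ccccc1; sodium iodide [Na+].[I-]
Why: Finkelstein exchange followed by SN2 quaternisation of the phosphine at the primary carbon should give the β-hydroxy phosphonium salt without touching C15.

Step 4
Reactants: 7 allyl bromoacetate
Product: 8 allyl diazoacetate
Conditions: TsNHNHTs, DBU, THF, 0 °C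
Reagents that add atoms: N,N′-ditosylhydrazine Cc1ccc(cc1)S(=O)(=O)NNS(=O)(=O)c1ccc(C)cc1
Why: N-alkylation of the ditosylhydrazine by the bromoacetate and base-induced loss of two sulfinates is an established diazoacetate synthesis.

Step 5
Reactants: 9 3-[(4-methoxybenzyl)oxy]propan-1-ol
Product: 10 3-[(4-methoxybenzyl)oxy]propanal
Conditions: TEMPO (cat.), PhI(OAc)2, CH2Cl2, rt
Reagents that add atoms: none
Why: Oxoammonium-mediated (TEMPO) oxidation of a primary alcohol stops at the aldehyde.

Step 6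
Reactants: 10 3-[(4-methoxybenzyl)oxy]propanal
Product: 11 (Z)-tert-butyl({3-[(4-methoxybenzyl)oxy]prop-1-en-1-yl}oxy)dimethylsilane
Conditions: TBSOTf, Et3N, CH2Cl2, 0 °C
Reagents that add atoms: tert-butyldimethylsilyl triflate CC(C)(C)[Si](C)(C)OS(=O)(=O)C(F)(F)F
Why: Soft enolisation (silyl triflate and amine) of the aldehyde should give mainly the Z-silyl enol ether, the E-isomer being removed by chromatography on base-washed silica.

Step 7
Reactants: 11 (Z)-silyl enol ether; 8 allyl diazoacetate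
Product: 12 allyl (1R,2R,3S)-2-[(TBS)oxy]-3-{[(4-methoxybenzyl)oxy]methyl}cyclopropane-1-carboxylate (OTBS and CH2OPMB cis; ester trans to both)
Conditions: CuOTf·0.5C6H6 (cat.), 2,2′-(propane-2,2-diyl)bis[(4S)-4-tert-butyl-4,5-dihydrooxazole] (cat.), CH2Cl2, rt, slow addition of 8
Reagents that add atoms: none
Why: Asymmetric cyclopropanation of an enol ether by a monovalent-copper/bis(oxazoline) carbenoid should retain the cis-alkene geometry, place the ester exo for steric reasons (the minor endo isomer is separated) and, through the chiral ligand, select the alkene face that fixes the future C12.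

Step 8
Reactants: 12 cyclopropane PMB ether
Product: 13 allyl (1R,2R,3S)-2-[(TBS)oxy]-3-(hydroxymethyl)cyclopropane-1-carboxylate
Conditions: DDQ, CH2Cl2/pH 7 buffer, 0 °C
Reagents that add atoms: none
Why: Oxidative PMB cleavage by DDQ is neutral and should leave the acid- and fluoride-sensitive siloxycyclopropane and the allyl ester intact.

Step 9
Reactants: 13 cyclopropylmethanol
Product: 14 allyl (1R,2R,3R)-2-[(TBS)oxy]-3-formylcyclopropane-1-carboxylate
Conditions: Dess–Martin periodinane, pyridine, CH2Cl2, 0 °C to rt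
Reagents that add atoms: none
Why: Dess–Martin oxidation under buffered conditions should give the aldehyde without epimerising the non-enolisable cyclopropane carbon.

Step 10
Reactants: 14 cyclopropanecarbaldehyde; 6 hydroxy phosphonium iodide; 15 hex-5-enoyl chloride
Product: 18 allyl (1R,2R,3R)-2-[(TBS)oxy]-3-[(1E,3S,5Z)-3-(hex-5-enoyloxy)octa-1,5-dien-1-yl]cyclopropane-1-carboxylate, via β-oxido ylide 16 (not isolated), via lithium alkoxide 17 (not isolated)
Conditions: 6, n-BuLi (2 equiv), THF, −78 to −25 °C; 14, −78 to 0 °C; then 15, 0 °C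
Reagents that add atoms: none
Why: In this β-oxido ylide Wittig olefination, 16 should add to the aldehyde, the lithium-bound betaines should equilibrate to the threo form (as in the Schlosser variant), and Ph3PO should be lost through the new, more hindered cyclopropylcarbinyl oxygen to give the 13E alkene, while the C15 alkoxide (configuration from 1) survives as 17 and is O-acylated in the same flask.

Step 11
Reactants: 18 siloxycyclopropane ester; 19 1-[(tert-butyldimethylsilyl)oxy]-1-methoxyethene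
Product: 21 allyl (1R,4R,5R)-4-[(TBS)oxy]-5-[(1E,3S,5Z)-3-(hex-5-enoyloxy)octa-1,5-dien-1-yl]-2-oxocyclopentane-1-carboxylate, via methyl silyl ketal 20 (not isolated)
Conditions: 19 (2 equiv), SnCl4 (1.2 equiv), CH2Cl2, −78 °C; aq. NaHCO3
Reagents that add atoms: none
Why: SnCl4 binds the cyclopropane ester and heterolyses the bond between the siloxy carbon (C11) and the ester carbon (C8) to a silyloxocarbenium/tin enolate pair; the CH2 carbon of 19 adds to C11 (Mukaiyama type), and the carboxonium ion then formed at C9 is captured by the C8 enolate in a 5-(enolexo)-exo-trig Claisen-type closure, the ketal 20 collapsing to the ketone. The closest known reaction type is the Lewis-acid-mediated formal [3+2] cycloaddition of 2-alkoxy- and 2-siloxycyclopropanecarboxylates with silyl enol ethers and ketene silyl acetals. C12 is not touched and keeps the configuration set in step 7. C11 should be set by attack of 19 anti to the departing C8 (inversion at C11, which is also the Felkin–Anh face if the enolate arm is the large group); because OTBS and the side chain are cis in 18, this places O11 trans to the C12 chain. C8 is an epimerisable β-keto ester centre and should settle trans to C12. The step needs cleavage of the C11–C8 bond only (the one bond lying between the oxygen donor and the ester acceptor) and capture of the cation faster than loss of the allylic C12–H or ionisation of the C15 allylic ester, which the low temperature and the excess of the strongly nucleophilic 19 should secure.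

Step 12
Reactants: 21 allyl β-keto ester
Product: 22 (2R,3R,4R)-2-allyl-4-[(TBS)oxy]-3-[(1E,3S,5Z)-3-(hex-5-enoyloxy)octa-1,5-dien-1-yl]cyclopentan-1-one
Conditions: Pd(PPh3)4 (cat.), THF, rt
Reagents that add atoms: none
Why: In this Tsuji decarboxylative allylation, zerovalent palladium ionises the allyl β-keto ester, CO2 is lost and the palladium enolate should be allylated at C8 anti to the C12 chain (C8 is epimerisable and settles trans in any case), the hindered secondary allylic ester at C15 being a much poorer substrate for ionisation.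

Step 13
Reactants: 22 diene ketone
Product: 23 prostaglandin E3 1,15-lactone 11-TBS ether [(5Z,13E,15S,17Z)-11α-[(TBS)oxy]-9-oxoprosta-5,13,17-trien-1,15-olide]
Conditions: cyclometalated ruthenium nitrato catalyst Ru(NO3)(=CH-C6H4-2-OiPr)(C,C-chelating 1-adamantyl-3-(2,6-diisopropylphenyl)imidazolidin-2-ylidene) (cat.), ClCH2CH2Cl, 60 °C, high dilution, static vacuum
Reagents that add atoms: none
Why: Z-selective ring-closing metathesis should engage only the two terminal alkenes and close the 13-membered ring through a side-bound metallacycle that gives the 5Z alkene under kinetic control, high dilution suppressing oligomers.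

Step 14
Reactants: 23 lactone TBS ether
Product: 24 prostaglandin E3 1,15-lactone [(5Z,13E,15S,17Z)-11α-hydroxy-9-oxoprosta-5,13,17-trien-1,15-olide]
Conditions: HF·pyridine, pyridine, THF, 0 °C
Reagents that add atoms: none
Why: Desilylation by buffered HF·pyridine frees the 11-hydroxyl without base, so the β-hydroxy ketone should not dehydrate.

Step 15
Reactants: 24 prostaglandin E3 1,15-lactone
Product: 25 prostaglandin E3 1,15-lactone 11-acetate (target)
Conditions: Ac2O, pyridine, DMAP (cat.), CH2Cl2, 0 °C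
Reagents that add atoms: acetic anhydride CC(=O)OC(C)=O
Why: DMAP-catalysed acylation of the only free hydroxyl at low temperature should give the 11-acetate before E1cB loss of acetate can set in.

**Compound list**

1 | (S)-epichlorohydrin | ClC[C@@H]1CO1 | starting material
2 | but-1-yne | CCC#C | starting material
3 | but-1-yn-1-yllithium | CCC#C[Li] | intermediate
4 | (S)-1-chlorohept-4-yn-2-ol | CCC#CC[C@H](O)CCl | intermediate
5 | (S,Z)-1-chlorohept-4-en-2-ol | CC/C=C\C[C@H](O)CCl | intermediate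
6 | [(2S,4Z)-2-hydroxyhept-4-en-1-yl]triphenylphosphonium iodide | CC/C=C\C[C@H](O)C[P+](c1ccccc1)(c1ccccc1)c1ccccc1.[I-] | intermediate
7 | allyl bromoacetate | C=CCOC(=O)CBr | starting material
8 | allyl diazoacetate | C=CCOC(=O)C=[N+]=[N-] | intermediate
9 | 3-[(4-methoxybenzyl)oxy]propan-1-ol | COc1ccc(COCCCO)cc1 | starting material
10 | 3-[(4-methoxybenzyl)oxy]propanal | COc1ccc(COCCC=O)cc1 | intermediate
11 | (Z)-tert-butyl({3-[(4-methoxybenzyl)oxy]prop-1-en-1-yl}oxy)dimethylsilane | COc1ccc(COC/C=C\O[Si](C)(C)C(C)(C)C)cc1 | intermediate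
12 | allyl (1R,2R,3S)-2-[(TBS)oxy]-3-{[(4-methoxybenzyl)oxy]methyl}cyclopropane-1-carboxylate | COc1ccc(COC[C@H]2[C@@H](O[Si](C)(C)C(C)(C)C)[C@@H]2C(=O)OCC=C)cc1 | intermediate
13 | allyl (1R,2R,3S)-2-[(TBS)oxy]-3-(hydroxymethyl)cyclopropane-1-carboxylate | OC[C@H]1[C@@H](O[Si](C)(C)C(C)(C)C)[C@@H]1C(=O)OCC=C | intermediate
14 | allyl (1R,2R,3R)-2-[(TBS)oxy]-3-formylcyclopropane-1-carboxylate | O=C[C@H]1[C@@H](O[Si](C)(C)C(C)(C)C)[C@@H]1C(=O)OCC=C | intermediate
15 | hex-5-enoyl chloride | C=CCCCC(=O)Cl | starting material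
16 | lithium (2S,4Z)-1-(triphenyl-λ5-phosphanylidene)hept-4-en-2-olate (β-oxido ylide) | CC/C=C\C[C@H]([O-])C=P(c1ccccc1)(c1ccccc1)c1ccccc1.[Li+] | intermediate
17 | lithium alkoxide of allyl (1R,2R,3R)-2-[(TBS)oxy]-3-[(1E,3S,5Z)-3-hydroxyocta-1,5-dien-1-yl]cyclopropane-1-carboxylate | CC/C=C\C[C@H]([O-])/C=C/[C@H]1[C@@H](O[Si](C)(C)C(C)(C)C)[C@@H]1C(=O)OCC=C.[Li+] | intermediate
18 | allyl (1R,2R,3R)-2-[(TBS)oxy]-3-[(1E,3S,5Z)-3-(hex-5-enoyloxy)octa-1,5-dien-1-yl]cyclopropane-1-carboxylate | CC/C=C\C[C@H](OC(=O)CCCC=C)/C=C/[C@H]1[C@@H](O[Si](C)(C)C(C)(C)C)[C@@H]1C(=O)OCC=C | intermediate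
19 | 1-[(tert-butyldimethylsilyl)oxy]-1-methoxyethene | C=C(OC)O[Si](C)(C)C(C)(C)C | starting material
20 | C9 methyl TBS ketal of 21 (allyl 2-methoxy-2,4-bis[(TBS)oxy]-5-[(1E,3S,5Z)-3-(hex-5-enoyloxy)octa-1,5-dien-1-yl]cyclopentane-1-carboxylate, 4R,5R) | CC/C=C\C[C@H](OC(=O)CCCC=C)/C=C/[C@H]1[C@H](O[Si](C)(C)C(C)(C)C)CC(OC)(O[Si](C)(C)C(C)(C)C)C1C(=O)OCC=C | intermediate
21 | allyl (1R,4R,5R)-4-[(TBS)oxy]-5-[(1E,3S,5Z)-3-(hex-5-enoyloxy)octa-1,5-dien-1-yl]-2-oxocyclopentane-1-carboxylate | CC/C=C\C[C@H](OC(=O)CCCC=C)/C=C/[C@H]1[C@H](O[Si](C)(C)C(C)(C)C)CC(=O)[C@@H]1C(=O)OCC=C | intermediate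
22 | (2R,3R,4R)-2-allyl-4-[(TBS)oxy]-3-[(1E,3S,5Z)-3-(hex-5-enoyloxy)octa-1,5-dien-1-yl]cyclopentan-1-one | CC/C=C\C[C@H](OC(=O)CCCC=C)/C=C/[C@H]1[C@H](O[Si](C)(C)C(C)(C)C)CC(=O)[C@@H]1CC=C | intermediate
23 | prostaglandin E3 1,15-lactone 11-TBS ether | CC/C=C\C[C@H]1/C=C/[C@H]2[C@H](O[Si](C)(C)C(C)(C)C)CC(=O)[C@@H]2C/C=C\CCCC(=O)O1 | intermediate
24 | prostaglandin E3 1,15-lactone | CC/C=C\C[C@H]1/C=C/[C@H]2[C@H](O)CC(=O)[C@@H]2C/C=C\CCCC(=O)O1 | intermediate
25 | prostaglandin E3 1,15-lactone 11-acetate | CC/C=C\C[C@H]1/C=C/[C@H]2[C@H](OC(C)=O)CC(=O)[C@@H]2C/C=C\CCCC(=O)O1 | target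

**Step count and risks**

Total step count: 15. Longest linear sequence: 11 steps (steps 5 to 15, from 9).

Steps most likely to fail:

1. Step 11. The ketene acetal may attack the C11 oxocarbenium ion with poor facial selectivity, and some OTBS may be lost by β-elimination, so that C11 is not set cleanly. Fallback: the C11 is then set by substrate control on the ring instead of in the annulation. The material is taken through step 12 and the fallback sets out from 22 (as a C11 mixture). DBU in CH2Cl2 eliminates the silanol from both epimers to give one compound, the cyclopentenone F1. Copper-catalysed conjugate borylation (CuCl, NaOtBu, bis[2-(diphenylphosphino)phenyl] ether, B2pin2, MeOH, THF) should add boron to C11 anti to the C12 chain and give the 11-boronate F2. Oxidation with retention (NaBO3, THF/H2O) gives the 11α-alcohol F3, and TBSOTf/2,6-lutidine returns to 22.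

2. Step 13. The catalyst may give incomplete Z-selectivity or engage the internal 17Z alkene, so that the macrocycle forms as an inseparable olefin mixture. Fallback: ring closure by alkyne metathesis and semihydrogenation, which sets out from 14. Alkoxide 17 is generated as in step 10 but quenched with hept-5-ynoyl chloride to give the heptynoate cyclopropane F4. Ring expansion with 19 and SnCl4 as in step 11 gives the keto ester F5. C-alkylation at C8 with 1-bromobut-2-yne (K2CO3, acetone) gives the quaternary keto ester F6. Pd(PPh3)4 and morpholine remove the allyl ester with decarboxylation to the diyne ketone F7. Ring-closing alkyne metathesis (Mo(≡CC6H4-4-OMe)(OSiPh3)3, toluene, 5 Å sieves) gives the cycloalkyne F8, and Lindlar semihydrogenation comes back to 23.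

3. Step 10. The dioxido phosphonium intermediate may lose Ph3PO through the C15 oxygen instead of the new one, or the betaines may not equilibrate, giving the wrong regio- or E/Z-isomer. Fallback: Julia–Kocienski olefination, which sets out from 5 and uses 14. Chlorohydrin 5 with 1-phenyl-1H-tetrazole-5-thiol and K2CO3 (via the epoxide) gives the hydroxy sulfide F9. TESCl/imidazole gives the TES ether F10, and (NH4)6Mo7O24/H2O2 gives the sulfone F11. Its potassium anion (KHMDS, DME, −60 °C) and 14 should give the 13E alkene F12. PPTS in MeOH removes the TES group selectively to give the allylic alcohol F13, and acylation with 15 (pyridine, DMAP) comes back to 18.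

Further compounds
F1 | step 11 | (4S,5R)-5-allyl-4-[(1E,3S,5Z)-3-(hex-5-enoyloxy)octa-1,5-dien-1-yl]cyclopent-2-en-1-one | CC/C=C\C[C@H](OC(=O)CCCC=C)/C=C/[C@H]1C=CC(=O)[C@@H]1CC=C
F2 | step 11 | (2R,3R,4R)-2-allyl-3-[(1E,3S,5Z)-3-(hex-5-enoyloxy)octa-1,5-dien-1-yl]-4-(4,4,5,5-tetramethyl-1,3,2-dioxaborolan-2-yl)cyclopentan-1-one | CC/C=C\C[C@H](OC(=O)CCCC=C)/C=C/[C@H]1[C@H](B2OC(C)(C)C(C)(C)O2)CC(=O)[C@@H]1CC=C
F3 | step 11 | (2R,3R,4R)-2-allyl-4-hydroxy-3-[(1E,3S,5Z)-3-(hex-5-enoyloxy)octa-1,5-dien-1-yl]cyclopentan-1-one | CC/C=C\C[C@H](OC(=O)CCCC=C)/C=C/[C@H]1[C@H](O)CC(=O)[C@@H]1CC=C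
F4 | step 13 | allyl (1R,2R,3R)-2-[(TBS)oxy]-3-[(1E,3S,5Z)-3-(hept-5-ynoyloxy)octa-1,5-dien-1-yl]cyclopropane-1-carboxylate | CC/C=C\C[C@H](OC(=O)CCCC#CC)/C=C/[C@H]1[C@@H](O[Si](C)(C)C(C)(C)C)[C@@H]1C(=O)OCC=C
F5 | step 13 | allyl (1R,4R,5R)-4-[(TBS)oxy]-5-[(1E,3S,5Z)-3-(hept-5-ynoyloxy)octa-1,5-dien-1-yl]-2-oxocyclopentane-1-carboxylate | CC/C=C\C[C@H](OC(=O)CCCC#CC)/C=C/[C@H]1[C@H](O[Si](C)(C)C(C)(C)C)CC(=O)[C@@H]1C(=O)OCC=C
F6 | step 13 | allyl 1-(but-2-yn-1-yl)-4-[(TBS)oxy]-5-[(1E,3S,5Z)-3-(hept-5-ynoyloxy)octa-1,5-dien-1-yl]-2-oxocyclopentane-1-carboxylate (4R,5R; butynyl trans to the C12 chain) | CC/C=C\C[C@H](OC(=O)CCCC#CC)/C=C/[C@H]1[C@H](O[Si](C)(C)C(C)(C)C)CC(=O)[C@@]1(CC#CC)C(=O)OCC=C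
F7 | step 13 | (2R,3R,4R)-2-(but-2-yn-1-yl)-4-[(TBS)oxy]-3-[(1E,3S,5Z)-3-(hept-5-ynoyloxy)octa-1,5-dien-1-yl]cyclopentan-1-one | CC/C=C\C[C@H](OC(=O)CCCC#CC)/C=C/[C@H]1[C@H](O[Si](C)(C)C(C)(C)C)CC(=O)[C@@H]1CC#CC
F8 | step 13 | (13E,15S,17Z)-11α-[(TBS)oxy]-9-oxoprosta-13,17-dien-5-yn-1,15-olide | CC/C=C\C[C@H]1/C=C/[C@H]2[C@H](O[Si](C)(C)C(C)(C)C)CC(=O)[C@@H]2CC#CCCCC(=O)O1
F9 | step 10 | (2S,4Z)-1-[(1-phenyl-1H-tetrazol-5-yl)sulfanyl]hept-4-en-2-ol | CC/C=C\C[C@H](O)CSc1nnnn1-c1ccccc1
F10 | step 10 | 1-phenyl-5-{[(2S,4Z)-2-[(triethylsilyl)oxy]hept-4-en-1-yl]sulfanyl}-1H-tetrazole | CC/C=C\C[C@H](O[Si](CC)(CC)CC)CSc1nnnn1-c1ccccc1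
F11 | step 10 | 1-phenyl-5-{[(2S,4Z)-2-[(triethylsilyl)oxy]hept-4-en-1-yl]sulfonyl}-1H-tetrazole | CC/C=C\C[C@H](O[Si](CC)(CC)CC)CS(=O)(=O)c1nnnn1-c1ccccc1
F12 | step 10 | allyl (1R,2R,3R)-2-[(TBS)oxy]-3-[(1E,3S,5Z)-3-[(triethylsilyl)oxy]octa-1,5-dien-1-yl]cyclopropane-1-carboxylate | CC/C=C\C[C@H](O[Si](CC)(CC)CC)/C=C/[C@H]1[C@@H](O[Si](C)(C)C(C)(C)C)[C@@H]1C(=O)OCC=C
F13 | step 10 | allyl (1R,2R,3R)-2-[(TBS)oxy]-3-[(1E,3S,5Z)-3-hydroxyocta-1,5-dien-1-yl]cyclopropane-1-carboxylate | CC/C=C\C[C@H](O)/C=C/[C@H]1[C@@H](O[Si](C)(C)C(C)(C)C)[C@@H]1C(=O)OCC=C
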